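**Plan**
1. Cuts: the C10–C11 alkenyl–alkenyl bond is cut last (alkenyl iodide + alkenyl stannane), then C10'–C11' in the same way. The central C11–C11' pentaene goes back to the C10 dialdehyde (C11=C12 and C11'=C12' by Takai–Hodgson olefination). On each end group, C9–CH3 and C10–I go back to a terminal C9≡C10 enyne, and on ring A the C6–C7 bond goes back to a Heck reaction.
2. Enabling feature: C10 and C11 are the unsubstituted CH ends of two E alkenes, C9(CH3)=C10 and C11=C12, inside the decaene, so their bond can form by a stereoretentive Pd-catalysed coupling under neutral conditions. The palmitate on C3 of ring A (the cyclohex-1-ene ring) and the free allylic hydroxyl on C3' of ring B (the cyclohex-2-ene ring) lie on opposite sides of this bond, so each half already carries its final oxygen function.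
3. Forward order: ring A iodide palmitate from (4R,6R)-4-hydroxy-2,2,6-trimethylcyclohexanone; ring B iodide from (R)-α-ionone; bis-stannane linchpin from the C10 dialdehyde; ring B iodide + linchpin give the C26 heptaenyl stannane; the last step joins it to the ring A iodide.
4. Stereochemistry: C3 comes from the hydroxy ketone and C6' from (R)-α-ionone. C3' is set by hydride delivery anti to the axial C1' methyl, trans to the C6' chain. All alkenes are E, from the Heck reaction, syn-methylalumination, Takai–Hodgson olefination and retention in both couplings.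

Key step: step 15

Assumption: (4R,6R)-4-hydroxy-2,2,6-trimethylcyclohexanone and enantiopure (R)-α-ionone are taken as purchasable chiral-pool materials; all polyenes are handled under argon with exclusion of light.

**Step 1**
Reactants: 1 (4R,6R)-4-hydroxy-2,2,6-trimethylcyclohexan-1-one
Product: 2 (4R,6R)-4-[(tert-butyldimethylsilyl)oxy]-2,2,6-trimethylcyclohexan-1-one
Conditions: TBSCl, imidazole, DMF, rt
Reagents that add atoms: tert-butyldimethylsilyl chloride, CC(C)(C)[Si](C)(C)Cl
Why: Silyl ether protection of the secondary alcohol masks the future C3 hydroxyl against the lithium amide and AlMe3 used later; the oxygen-bearing stereocentre is carried over unchanged.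

**Step 2**
Reactants: 2 (4R,6R)-4-[(tert-butyldimethylsilyl)oxy]-2,2,6-trimethylcyclohexan-1-one
Product: 4 (4R)-4-[(tert-butyldimethylsilyl)oxy]-2,6,6-trimethylcyclohex-1-en-1-yl trifluoromethanesulfonate, via lithium enolate 3 (not isolated)
Conditions: LiN(i-Pr)2 (LDA), THF, −78 → 0 °C; PhNTf2, 0 °C → rt
Reagents that add atoms: N-phenylbis(trifluoromethanesulfonimide), O=S(=O)(N(c1ccccc1)S(=O)(=O)C(F)(F)F)C(F)(F)F
Why: Enol triflate formation: the other α-carbon is quaternary, so deprotonation can occur only at the methyl-bearing carbon and O-triflation gives the single tetrasubstituted alkenyl triflate (the future C5=C6 alkene of ring A); the methyl-bearing stereocentre is erased on purpose and the silyloxy centre is untouched.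

**Step 3**
Reactants: 4 (4R)-4-[(tert-butyldimethylsilyl)oxy]-2,6,6-trimethylcyclohex-1-en-1-yl trifluoromethanesulfonate; 5 but-3-en-2-one
Product: 6 (3E)-4-[(4R)-4-[(tert-butyldimethylsilyl)oxy]-2,6,6-trimethylcyclohex-1-en-1-yl]but-3-en-2-one
Conditions: Pd(OAc)2 (5 mol%), PPh3 (10 mol%), Et3N, DMF, 70 °C
Reagents that add atoms: none
Why: Heck reaction: oxidative addition of the alkenyl triflate, syn insertion of the enone with the ring carbon going to the terminal CH2, and syn β-hydride elimination should give the E-C7=C8 dienone and form the C6–C7 bond.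

**Step 4**
Reactants: 6 (3E)-4-[(4R)-4-[(tert-butyldimethylsilyl)oxy]-2,6,6-trimethylcyclohex-1-en-1-yl]but-3-en-2-one
Product: 10 {[(1R)-4-[(1E)-but-1-en-3-yn-1-yl]-3,5,5-trimethylcyclohex-3-en-1-yl]oxy}(tert-butyl)dimethylsilane, via lithium dienolate 7 (not isolated), via enol phosphate 8 (not isolated), via lithium acetylide 9 (not isolated)
Conditions: LiN(i-Pr)2 (1.05 equiv), THF, −78 °C; ClP(O)(OEt)2, −78 °C → rt; then LiN(i-Pr)2 (2.3 equiv), THF, −78 °C → rt; H2O
Reagents that add atoms: none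
Why: Methyl ketone to terminal alkyne through the enol phosphate: kinetic deprotonation at the methyl group, O-phosphorylation, base-induced elimination of diethyl phosphate and protonation of the acetylide on work-up should give the (E)-enyne with C9≡C10 in place; no stereocentre is involved.

**Step 5**
Reactants: 10 {[(1R)-4-[(1E)-but-1-en-3-yn-1-yl]-3,5,5-trimethylcyclohex-3-en-1-yl]oxy}(tert-butyl)dimethylsilane
Product: 12 tert-butyl{[(1R)-4-[(1E,3E)-4-iodo-3-methylbuta-1,3-dien-1-yl]-3,5,5-trimethylcyclohex-3-en-1-yl]oxy}dimethylsilane, via alkenylalane 11 (not isolated)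
Conditions: AlMe3 (2.5 equiv), Cp2ZrCl2 (0.3 equiv), CH2Cl2, 0 °C → rt; then I2, THF, −30 → 0 °C
Reagents that add atoms: trimethylaluminium, C[Al](C)C; iodine, II
Why: Zirconium-catalysed methylalumination (Negishi carboalumination) adds CH3 and Al syn across the terminal alkyne with CH3 on the internal carbon, and iodinolysis of the C–Al bond with retention should give the (E)-2-methylalkenyl iodide, which fixes the C9 methyl group and the E-C9=C10 alkene in one operation.

**Step 6**
Reactants: 12 tert-butyl{[(1R)-4-[(1E,3E)-4-iodo-3-methylbuta-1,3-dien-1-yl]-3,5,5-trimethylcyclohex-3-en-1-yl]oxy}dimethylsilane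
Product: 13 (1R)-4-[(1E,3E)-4-iodo-3-methylbuta-1,3-dien-1-yl]-3,5,5-trimethylcyclohex-3-en-1-ol
Conditions: Bu4NF, THF, 0 °C → rt
Reagents that add atoms: none
Why: Fluoride-mediated silyl ether cleavage frees the C3 hydroxyl; the alkenyl iodide has no hydrogen on C9 and so cannot eliminate to an alkyne.

**Step 7**
Reactants: 13 (1R)-4-[(1E,3E)-4-iodo-3-methylbuta-1,3-dien-1-yl]-3,5,5-trimethylcyclohex-3-en-1-ol; 14 hexadecanoyl chloride
Product: 15 (1R)-4-[(1E,3E)-4-iodo-3-methylbuta-1,3-dien-1-yl]-3,5,5-trimethylcyclohex-3-en-1-yl hexadecanoate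
Conditions: pyridine, DMAP (cat.), CH2Cl2, 0 °C → rt
Reagents that add atoms: none
Why: O-Acylation with an acid chloride under nucleophilic catalysis installs the palmitate on C3 with retention, since the C–O bond of the stereocentre is not broken.

**Step 8**
Reactants: 16 (3E)-4-[(1R)-2,6,6-trimethylcyclohex-2-en-1-yl]but-3-en-2-one, (R)-α-ionone
Product: 20 (6R)-6-[(1E)-but-1-en-3-yn-1-yl]-1,5,5-trimethylcyclohex-1-ene, via lithium dienolate 17 (not isolated), via enol phosphate 18 (not isolated), via lithium acetylide 19 (not isolated)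
Conditions: LiN(i-Pr)2 (1.05 equiv), THF, −78 °C; ClP(O)(OEt)2, −78 °C → rt; then LiN(i-Pr)2 (2.2 equiv), THF, −78 → −20 °C; H2O
Reagents that add atoms: none
Why: Methyl ketone to terminal alkyne through the enol phosphate as in step 4; kinetic deprotonation occurs at the methyl group and the elimination stage is kept cold, so the doubly allylic C6–H stereocentre should not be deprotonated.

**Step 9**
Reactants: 20 (6R)-6-[(1E)-but-1-en-3-yn-1-yl]-1,5,5-trimethylcyclohex-1-ene
Product: 21 (4R)-4-[(1E)-but-1-en-3-yn-1-yl]-3,5,5-trimethylcyclohex-2-en-1-one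
Conditions: t-BuOOH (in decane, 5 equiv), Mn(OAc)3·2H2O (10 mol%), 3 Å MS, EtOAc, rt
Reagents that add atoms: tert-butyl hydroperoxide, CC(C)(C)OO
Why: Metal-catalysed allylic C–H oxidation with tert-butyl hydroperoxide (peroxyl-radical chain, mixed peroxide collapsing to the enone) should attack the unhindered secondary allylic C3 methylene, the tertiary C6–H being shielded by the geminal methyls and the C5 methyl; the medium is neutral, so the now vinylogously acidic C6 centre should keep its configuration.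

**Step 10**
Reactants: 21 (4R)-4-[(1E)-but-1-en-3-yn-1-yl]-3,5,5-trimethylcyclohex-2-en-1-one
Product: 22 (1R,4R)-4-[(1E)-but-1-en-3-yn-1-yl]-3,5,5-trimethylcyclohex-2-en-1-ol
Conditions: LiBH(s-Bu)3, THF, −78 °C; H2O
Reagents that add atoms: none
Why: 1,2-Reduction of a β,β-disubstituted cyclohexenone by a bulky trialkylborohydride (conjugate reduction is blocked by the C5 methyl): with the C6 chain pseudo-axial to avoid A(1,2) strain with the C5 methyl, the axial C1 methyl shields the opposite face, so hydride should enter equatorially on the chain side and place the new C3 hydroxyl trans to the chain, that is 3R.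

**Step 11**
Reactants: 22 (1R,4R)-4-[(1E)-but-1-en-3-yn-1-yl]-3,5,5-trimethylcyclohex-2-en-1-ol
Product: 25 (1R,4R)-4-[(1E,3E)-4-iodo-3-methylbuta-1,3-dien-1-yl]-3,5,5-trimethylcyclohex-2-en-1-ol, via aluminium alkoxide 23 (not isolated), via alkenylalane 24 (not isolated)
Conditions: AlMe3 (3.5 equiv), Cp2ZrCl2 (0.3 equiv), CH2Cl2, 0 °C → rt; then I2, THF, −30 → 0 °C; aq. NaHCO3/Na2S2O3
Reagents that add atoms: trimethylaluminium, C[Al](C)C; iodine, II
Why: Negishi carboalumination–iodinolysis as in step 5, run on the aluminium alkoxide formed in situ from the free alcohol so that no protecting group is needed; syn addition sets the E-C9'=C10' alkene and the ring stereocentres take no part.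

**Step 12**
Reactants: 26 dibromomethane; 27 tributyltin chloride
Product: 29 tributyl(dibromomethyl)stannane, via dibromomethyllithium 28 (not isolated)
Conditions: LiN(i-Pr)2, THF, −90 °C; then Bu3SnCl, −90 → −40 °C
Reagents that add atoms: none
Why: Deprotonation of dibromomethane gives the carbenoid LiCHBr2, which is trapped by nucleophilic substitution at tin below the temperature at which it undergoes α-elimination.

**Step 13**
Reactants: 30 (2E,4E,6E)-2,7-dimethylocta-2,4,6-trienedial; 29 tributyl(dibromomethyl)stannane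
Product: 31 [(1E,3E,5E,7E,9E)-3,8-dimethyldeca-1,3,5,7,9-pentaene-1,10-diyl]bis(tributylstannane)
Conditions: 29 (4 equiv), CrCl2 (16 equiv), LiI (8 equiv), THF/DMF, rt, dark
Reagents that add atoms: none
Why: Twofold Takai–Hodgson olefination: CrCl2 turns the gem-dibromide into a geminal dichromium species that adds to each aldehyde and eliminates anti, which should give the E-alkenyl stannane at both ends (C11=C12 and C11'=C12').

**Step 14**
Reactants: 25 (1R,4R)-4-[(1E,3E)-4-iodo-3-methylbuta-1,3-dien-1-yl]-3,5,5-trimethylcyclohex-2-en-1-ol; 31 [(1E,3E,5E,7E,9E)-3,8-dimethyldeca-1,3,5,7,9-pentaene-1,10-diyl]bis(tributylstannane)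
Product: 32 (1R,4R)-4-[(1E,3E,5E,7E,9E,11E,13E)-3,7,12-trimethyl-14-(tributylstannyl)tetradeca-1,3,5,7,9,11,13-heptaen-1-yl]-3,5,5-trimethylcyclohex-2-en-1-ol
Conditions: 31 (3 equiv), Pd2(dba)3 (2.5 mol%), AsPh3 (20 mol%), NMP, 25 °C, dark
Reagents that add atoms: none
Why: Stille coupling (oxidative addition of the C10'–I bond, tin-to-palladium transmetalation, reductive elimination) with retention at both alkenes forms C10'–C11'; the linchpin is used in excess so that one tin terminus reacts, and the hydroxyl-bearing product should separate easily from the non-polar bis-stannane, which is recovered.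

**Step 15**
Reactants: 15 (1R)-4-[(1E,3E)-4-iodo-3-methylbuta-1,3-dien-1-yl]-3,5,5-trimethylcyclohex-3-en-1-yl hexadecanoate; 32 (1R,4R)-4-[(1E,3E,5E,7E,9E,11E,13E)-3,7,12-trimethyl-14-(tributylstannyl)tetradeca-1,3,5,7,9,11,13-heptaen-1-yl]-3,5,5-trimethylcyclohex-2-en-1-ol
Product: 33 (3R,3'R,6'R)-3'-hydroxy-β,ε-caroten-3-yl hexadecanoate
Conditions: Pd2(dba)3 (5 mol%), AsPh3 (40 mol%), THF/NMP, 25–40 °C, Ar, dark
Reagents that add atoms: none
Why: Stille alkenyl–alkenyl cross-coupling: zerovalent palladium inserts into the C10–I bond of 15, the C11 alkenyl group of 32 passes from tin to palladium (the slow step, which AsPh3 and the polar solvent accelerate), and reductive elimination forms the C10–C11 single bond and completes the decaene. The closest known reaction type is the Stille coupling of 1-iodo-2-methyl-1,3-dienes with polyenyl stannanes, here applied to two different, fully functionalised halves. No ring is closed and no stereocentre is created; C3, C3' and C6' lie far from the reacting atoms. The step needs retention of the E geometry at C9=C10 and C11=C12, which oxidative addition, transmetalation and reductive elimination at sp2 carbon all deliver. It also needs reaction at the C–I bond only, which the substrate secures because the palmitate, the free allylic C3' hydroxyl and the doubly allylic C6'–H meet neither base nor acid nor a nucleophile. Because the ester already sits on ring A and the free hydroxyl on ring B, the two oxygen functions are told apart by the choice of bond, and nothing has to be protected or unmasked on the C40 polyene.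

**Compound list**
1 | (4R,6R)-4-hydroxy-2,2,6-trimethylcyclohexan-1-one | CC1(C)C[C@H](O)C[C@@H](C)C1=O | starting material
2 | (4R,6R)-4-[(tert-butyldimethylsilyl)oxy]-2,2,6-trimethylcyclohexan-1-one | CC1(C)C[C@H](O[Si](C)(C)C(C)(C)C)C[C@@H](C)C1=O | intermediate
3 | lithium (4R)-4-[(tert-butyldimethylsilyl)oxy]-2,6,6-trimethylcyclohex-1-en-1-olate (not isolated) | CC(C)(C)[Si](C)(C)O[C@@H]1CC(C)=C(O[Li])C(C)(C)C1 | intermediate
4 | (4R)-4-[(tert-butyldimethylsilyl)oxy]-2,6,6-trimethylcyclohex-1-en-1-yl trifluoromethanesulfonate | CC(C)(C)[Si](C)(C)O[C@@H]1CC(C)=C(OS(=O)(=O)C(F)(F)F)C(C)(C)C1 | intermediate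
5 | but-3-en-2-one | CC(=O)C=C | starting material
6 | (3E)-4-[(4R)-4-[(tert-butyldimethylsilyl)oxy]-2,6,6-trimethylcyclohex-1-en-1-yl]but-3-en-2-one | CC(C)(C)[Si](C)(C)O[C@@H]1CC(C)=C(/C=C/C(C)=O)C(C)(C)C1 | intermediate
7 | lithium (3E)-4-[(4R)-4-[(tert-butyldimethylsilyl)oxy]-2,6,6-trimethylcyclohex-1-en-1-yl]buta-1,3-dien-2-olate (not isolated) | CC(C)(C)[Si](C)(C)O[C@@H]1CC(C)=C(/C=C/C(=C)O[Li])C(C)(C)C1 | intermediate
8 | (3E)-4-[(4R)-4-[(tert-butyldimethylsilyl)oxy]-2,6,6-trimethylcyclohex-1-en-1-yl]buta-1,3-dien-2-yl diethyl phosphate (not isolated) | CC(C)(C)[Si](C)(C)O[C@@H]1CC(C)=C(/C=C/C(=C)OP(=O)(OCC)OCC)C(C)(C)C1 | intermediate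
9 | lithium acetylide of 10 (not isolated) | CC(C)(C)[Si](C)(C)O[C@@H]1CC(C)=C(/C=C/C#C[Li])C(C)(C)C1 | intermediate
10 | {[(1R)-4-[(1E)-but-1-en-3-yn-1-yl]-3,5,5-trimethylcyclohex-3-en-1-yl]oxy}(tert-butyl)dimethylsilane | CC(C)(C)[Si](C)(C)O[C@@H]1CC(C)=C(/C=C/C#C)C(C)(C)C1 | intermediate
11 | {(1E,3E)-4-[(4R)-4-[(tert-butyldimethylsilyl)oxy]-2,6,6-trimethylcyclohex-1-en-1-yl]-2-methylbuta-1,3-dien-1-yl}dimethylalumane (not isolated) | CC(C)(C)[Si](C)(C)O[C@@H]1CC(C)=C(/C=C/C(C)=C/[Al](C)C)C(C)(C)C1 | intermediate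
12 | tert-butyl{[(1R)-4-[(1E,3E)-4-iodo-3-methylbuta-1,3-dien-1-yl]-3,5,5-trimethylcyclohex-3-en-1-yl]oxy}dimethylsilane | CC(C)(C)[Si](C)(C)O[C@@H]1CC(C)=C(/C=C/C(C)=C/I)C(C)(C)C1 | intermediate
13 | (1R)-4-[(1E,3E)-4-iodo-3-methylbuta-1,3-dien-1-yl]-3,5,5-trimethylcyclohex-3-en-1-ol | O[C@@H]1CC(C)=C(/C=C/C(C)=C/I)C(C)(C)C1 | intermediate
14 | hexadecanoyl chloride | CCCCCCCCCCCCCCCC(=O)Cl | starting material
15 | (1R)-4-[(1E,3E)-4-iodo-3-methylbuta-1,3-dien-1-yl]-3,5,5-trimethylcyclohex-3-en-1-yl hexadecanoate | CCCCCCCCCCCCCCCC(=O)O[C@@H]1CC(C)=C(/C=C/C(C)=C/I)C(C)(C)C1 | intermediate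
16 | (3E)-4-[(1R)-2,6,6-trimethylcyclohex-2-en-1-yl]but-3-en-2-one, (R)-α-ionone | CC(=O)/C=C/[C@H]1C(C)=CCCC1(C)C | starting material
17 | lithium (3E)-4-[(1R)-2,6,6-trimethylcyclohex-2-en-1-yl]buta-1,3-dien-2-olate (not isolated) | C=C(O[Li])/C=C/[C@H]1C(C)=CCCC1(C)C | intermediate
18 | diethyl (3E)-4-[(1R)-2,6,6-trimethylcyclohex-2-en-1-yl]buta-1,3-dien-2-yl phosphate (not isolated) | C=C(OP(=O)(OCC)OCC)/C=C/[C@H]1C(C)=CCCC1(C)C | intermediate
19 | lithium acetylide of 20 (not isolated) | [Li]C#C/C=C/[C@H]1C(C)=CCCC1(C)C | intermediate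
20 | (6R)-6-[(1E)-but-1-en-3-yn-1-yl]-1,5,5-trimethylcyclohex-1-ene | C#C/C=C/[C@H]1C(C)=CCCC1(C)C | intermediate
21 | (4R)-4-[(1E)-but-1-en-3-yn-1-yl]-3,5,5-trimethylcyclohex-2-en-1-one | C#C/C=C/[C@H]1C(C)=CC(=O)CC1(C)C | intermediate
22 | (1R,4R)-4-[(1E)-but-1-en-3-yn-1-yl]-3,5,5-trimethylcyclohex-2-en-1-ol | C#C/C=C/[C@H]1C(C)=C[C@H](O)CC1(C)C | intermediate
23 | dimethylaluminium alkoxide of 22 (not isolated) | C#C/C=C/[C@H]1C(C)=C[C@H](O[Al](C)C)CC1(C)C | intermediate
24 | (1E,3E)-2-methylbuta-1,3-dienyl(dimethyl)alumane bearing the ring O-dimethylaluminium alkoxide (not isolated) | C[Al](C)/C=C(C)/C=C/[C@H]1C(C)=C[C@H](O[Al](C)C)CC1(C)C | intermediate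
25 | (1R,4R)-4-[(1E,3E)-4-iodo-3-methylbuta-1,3-dien-1-yl]-3,5,5-trimethylcyclohex-2-en-1-ol | I/C=C(C)/C=C/[C@H]1C(C)=C[C@H](O)CC1(C)C | intermediate
26 | dibromomethane | BrCBr | starting material
27 | tributyltin chloride | CCCC[Sn](Cl)(CCCC)CCCC | starting material
28 | dibromomethyllithium (not isolated) | [Li]C(Br)Br | intermediate
29 | tributyl(dibromomethyl)stannane | CCCC[Sn](CCCC)(CCCC)C(Br)Br | intermediate
30 | (2E,4E,6E)-2,7-dimethylocta-2,4,6-trienedial | O=C/C(C)=C/C=C/C=C(C)/C=O | starting material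
31 | [(1E,3E,5E,7E,9E)-3,8-dimethyldeca-1,3,5,7,9-pentaene-1,10-diyl]bis(tributylstannane) | CCCC[Sn](CCCC)(CCCC)/C=C/C(C)=C/C=C/C=C(C)/C=C/[Sn](CCCC)(CCCC)CCCC | intermediate
32 | (1R,4R)-4-[(1E,3E,5E,7E,9E,11E,13E)-3,7,12-trimethyl-14-(tributylstannyl)tetradeca-1,3,5,7,9,11,13-heptaen-1-yl]-3,5,5-trimethylcyclohex-2-en-1-ol | CCCC[Sn](CCCC)(CCCC)/C=C/C(C)=C/C=C/C=C(C)/C=C/C=C(C)/C=C/[C@H]1C(C)=C[C@H](O)CC1(C)C | intermediate
33 | (3R,3'R,6'R)-3'-hydroxy-β,ε-caroten-3-yl hexadecanoate | CCCCCCCCCCCCCCCC(=O)O[C@@H]1CC(C)=C(/C=C/C(C)=C/C=C/C(C)=C/C=C/C=C(C)/C=C/C=C(C)/C=C/[C@H]2C(C)=C[C@H](O)CC2(C)C)C(C)(C)C1 | target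

**Totals**
Total step count: 15. Longest linear sequence: 8 steps (steps 1–7, then step 15).

**Steps most likely to fail**

Step 10: hydride delivery to the ring enone may show poor facial selectivity, so that the C3',C6'-cis epimer forms alongside the wanted trans alcohol. The fallback sets out from 21 and converges the wrong epimer instead of discarding it. Luche reduction (NaBH4, CeCl3·7H2O, MeOH, −78 °C), in which the small hydride should favour axial attack, gives the cis alcohol (1S,4R)-4-[(1E)-but-1-en-3-yn-1-yl]-3,5,5-trimethylcyclohex-2-en-1-ol F1. The same compound, where it arises as the minor product of step 10, is fed in here. Mitsunobu inversion (4-nitrobenzoic acid, PPh3, DIAD, THF, 0 °C) then gives the trans ester (1R,4R)-4-[(1E)-but-1-en-3-yn-1-yl]-3,5,5-trimethylcyclohex-2-en-1-yl 4-nitrobenzoate F2, and methanolysis (K2CO3, MeOH, rt) returns to the route at 22.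

Step 14: both tin termini of the linchpin may couple, and the polyenyl stannanes may lose tin by protonolysis during chromatography. The fallback sets out from 30 and differentiates the two ends through an aldehyde, so that the valuable iodide 25 is never used in a statistical step. Mono-olefination of 30 (in excess) with 29 (CrCl2, LiI, THF/DMF) gives (2E,4E,6E,8E)-2,7-dimethyl-9-(tributylstannyl)nona-2,4,6,8-tetraenal F3. Stille coupling of F3 with 25 (Pd2(dba)3, AsPh3, NMP, rt) gives (3R,6R)-3-hydroxy-12'-apo-ε-caroten-12'-al F4. A second Takai–Hodgson olefination of F4 with 29 returns to the route at 32.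

Step 15: tin-to-palladium transfer from the long polyenyl stannane may be slow, so that protodestannylation, stannane homocoupling and light- or heat-induced E/Z isomerisation of the decaene compete. The fallback forms the same bond by a boron-based coupling with reversed polarity. From 15, Miyaura borylation (B2pin2, PdCl2(PPh3)2, PPh3, KOPh, toluene, 50 °C) gives (1R)-3,5,5-trimethyl-4-[(1E,3E)-3-methyl-4-(4,4,5,5-tetramethyl-1,3,2-dioxaborolan-2-yl)buta-1,3-dien-1-yl]cyclohex-3-en-1-yl hexadecanoate F5. From 32, iododestannylation (I2, CH2Cl2, −78 → 0 °C) gives (1R,4R)-4-[(1E,3E,5E,7E,9E,11E,13E)-14-iodo-3,7,12-trimethyltetradeca-1,3,5,7,9,11,13-heptaen-1-yl]-3,5,5-trimethylcyclohex-2-en-1-ol F6. Suzuki–Miyaura coupling of F5 with F6 (Pd(PPh3)4, aq. K3PO4, THF, rt) comes back to the route at 33.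

**Further compounds**
F1 | step 10 | (1S,4R)-4-[(1E)-but-1-en-3-yn-1-yl]-3,5,5-trimethylcyclohex-2-en-1-ol | C#C/C=C/[C@H]1C(C)=C[C@@H](O)CC1(C)C
F2 | step 10 | (1R,4R)-4-[(1E)-but-1-en-3-yn-1-yl]-3,5,5-trimethylcyclohex-2-en-1-yl 4-nitrobenzoate | C#C/C=C/[C@H]1C(C)=C[C@H](OC(=O)c2ccc(cc2)[N+](=O)[O-])CC1(C)C
F3 | step 14 | (2E,4E,6E,8E)-2,7-dimethyl-9-(tributylstannyl)nona-2,4,6,8-tetraenal | CCCC[Sn](CCCC)(CCCC)/C=C/C(C)=C/C=C/C=C(C)/C=O
F4 | step 14 | (3R,6R)-3-hydroxy-12'-apo-ε-caroten-12'-al | O=C/C(C)=C/C=C/C=C(C)/C=C/C=C(C)/C=C/[C@H]1C(C)=C[C@H](O)CC1(C)C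
F5 | step 15 | (1R)-3,5,5-trimethyl-4-[(1E,3E)-3-methyl-4-(4,4,5,5-tetramethyl-1,3,2-dioxaborolan-2-yl)buta-1,3-dien-1-yl]cyclohex-3-en-1-yl hexadecanoate | CCCCCCCCCCCCCCCC(=O)O[C@@H]1CC(C)=C(/C=C/C(C)=C/B2OC(C)(C)C(C)(C)O2)C(C)(C)C1
F6 | step 15 | (1R,4R)-4-[(1E,3E,5E,7E,9E,11E,13E)-14-iodo-3,7,12-trimethyltetradeca-1,3,5,7,9,11,13-heptaen-1-yl]-3,5,5-trimethylcyclohex-2-en-1-ol | I/C=C/C(C)=C/C=C/C=C(C)/C=C/C=C(C)/C=C/[C@H]1C(C)=C[C@H](O)CC1(C)C
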